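**Retrosynthetic overview**
- Feature: ring B holds the quaternary C10 between C9 (bearing C11) and C8 (bearing C17). This is the pattern of a cyclohexadiene made from a ring-A 1-vinyl-2-methylcyclohexene (C10=C5–C6=C7) and a 4-oxygenated but-2-ynoate (C11–C9≡C8–C17).
- End game: 19-O-acetyl and silyl ethers last; C12–C13 by Stille coupling of an (E)-C11=C12 vinyl iodide with a preformed 3-stannylbutenolide; C11=C12 by Takai olefination of the C9 aldehyde.
- C9–H and the C8=C17 methylene come from reductive transposition of the C17 carbonate across the C8=C9 enoate; C5–H comes from HAT hydrogenation of C5=C6.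
- Ring B is closed by an intermolecular Diels–Alder reaction (C7–C8 and C9–C10). Ring A is present from the start, ring B is formed second, the butenolide is attached ready-made.
- Diene from 2-methylcyclohexane-1,3-dione: C-allylation, enzymatic desymmetrising reduction (C3, C4), allyl degraded to C19 CH2OTBS, C10 methylation, enol triflate, vinylation.

Key step: step 11

Remark: labdane numbering (C1–C20) is used for all ring compounds, and the (R)-selective ketoreductase of step 2 is assumed to be picked from a commercial enzyme panel.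

**Route**

Step 1
Reactants: 1 2-methylcyclohexane-1,3-dione; 2 allyl acetate
Product: 3 2-allyl-2-methylcyclohexane-1,3-dione
Conditions: Pd(PPh3)4 (cat.), DBU, PhMe, 80 °C
Reagents that add atoms: none
Why: Tsuji–Trost allylation: the soft dione enolate attacks the π-allylpalladium complex at carbon and any O-allyl enol ether re-ionises under the catalyst, so the 2,2-disubstituted dione should be the product.

Step 2
Reactants: 3 2-allyl-2-methylcyclohexane-1,3-dione
Product: 4 (2R,3R)-3-hydroxy-2-methyl-2-(prop-2-en-1-yl)cyclohexan-1-one (allyl cis to OH)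
Conditions: anti-Prelog ketoreductase (panel hit), NADP+ (cat.), i-PrOH, phosphate buffer pH 7, 30 °C
Reagents that add atoms: none
Why: Ketoreductase-catalysed desymmetrising reduction: hydride from NADPH goes to one enantiotopic carbonyl on its anti-Prelog face, which sets C3 (R) and at the same time makes C4 stereogenic (R, allyl cis to the hydroxyl).

Step 3
Reactants: 4 (2R,3R)-ketol
Product: 5 (2R,3R)-2-allyl-3-[(tert-butyldimethylsilyl)oxy]-2-methylcyclohexan-1-one
Conditions: TBSCl, imidazole, DMF, 40 °C
Reagents that add atoms: tert-butyldimethylsilyl chloride, CC(C)(C)[Si](C)(C)Cl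
Why: Silyl ether formation; the imidazole conditions are too mild to trigger retro-aldol opening of the β-hydroxy ketone.

Step 4
Reactants: 5 allyl ketone TBS ether
Product: 6 (2R,3R)-3-[(tert-butyldimethylsilyl)oxy]-2-methyl-2-[(E)-prop-1-en-1-yl]cyclohexan-1-one
Conditions: RuHCl(CO)(PPh3)3 (cat.), PhMe, 90 °C
Reagents that add atoms: none
Why: Ruthenium hydride alkene isomerisation (hydrometalation/β-hydride elimination): the double bond moves one position into the preferred internal place and cannot travel further because C4 is quaternary.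

Step 5
Reactants: 6 propenyl ketone
Product: 8 (2R,3R,6RS)-3-[(tert-butyldimethylsilyl)oxy]-2,6-dimethyl-2-[(E)-prop-1-en-1-yl]cyclohexan-1-one, via lithium enolate 7 (not isolated)
Conditions: LDA, THF, −78 °C; MeI, −78 → 0 °C
Reagents that add atoms: iodomethane, CI
Why: Kinetic enolate alkylation: C4 is quaternary, so only the C10 methylene can be deprotonated and is methylated once; the new centre is a mixture that is erased in step 6.

Step 6
Reactants: 8 C10-methyl ketone
Product: 10 (5R,6R)-5-[(tert-butyldimethylsilyl)oxy]-2,6-dimethyl-6-[(E)-prop-1-en-1-yl]cyclohex-1-en-1-yl trifluoromethanesulfonate, via potassium enolate 9 (not isolated)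
Conditions: KHMDS, THF, −78 → 0 °C; PhNTf2, −78 °C → rt
Reagents that add atoms: N-phenylbis(trifluoromethanesulfonimide), O=S(=O)(N(c1ccccc1)S(=O)(=O)C(F)(F)F)C(F)(F)F
Why: Enol triflate formation: the only remaining α-hydrogen is on C10, so deprotonation gives the single tetrasubstituted C5=C10 enolate, which is sulfonylated on oxygen.

Step 7
Reactants: 10 propenyl enol triflate
Product: 12 (5R,6R)-5-[(tert-butyldimethylsilyl)oxy]-6-(hydroxymethyl)-2,6-dimethylcyclohex-1-en-1-yl trifluoromethanesulfonate, via C19 aldehyde 11 (not isolated)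
Conditions: OsO4 (cat.), NaIO4, 2,6-lutidine, dioxane/H2O, rt; then NaBH4, EtOH, 0 °C
Reagents that add atoms: sodium periodate, [Na+].[O-]I(=O)(=O)=O, with catalytic osmium tetroxide, O=[Os](=O)(=O)=O (source of the C19 oxygen)
Why: Lemieux–Johnson cleavage then borohydride reduction: osmium tetroxide should select the disubstituted propenyl alkene over the hindered, electron-poor tetrasubstituted enol triflate, periodate cuts the diol to the C19 aldehyde and NaBH4 reduces it without touching the triflate; a silyl shift between O3 and O19 would be harmless because step 8 silylates whichever oxygen is free.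

Step 8
Reactants: 12 C19 alcohol
Product: 13 (5R,6R)-5-[(tert-butyldimethylsilyl)oxy]-6-{[(tert-butyldimethylsilyl)oxy]methyl}-2,6-dimethylcyclohex-1-en-1-yl trifluoromethanesulfonate
Conditions: TBSCl, imidazole, DMAP (cat.), DMF, rt
Reagents that add atoms: tert-butyldimethylsilyl chloride, CC(C)(C)[Si](C)(C)Cl
Why: Silyl ether formation at the free hydroxyl gives the bis-TBS ether and puts a bulky group on C19 for the facial control of step 11.

Step 9
Reactants: 13 bis-TBS enol triflate
Product: 14 ring-A diene, tert-butyl{[(1R,6R)-6-[(tert-butyldimethylsilyl)oxy]-2-ethenyl-1,3-dimethylcyclohex-2-en-1-yl]methoxy}dimethylsilane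
Conditions: tributyl(vinyl)stannane, Pd(PPh3)4 (cat.), CuCl, LiCl, DMSO, 60 °C
Reagents that add atoms: tributyl(vinyl)stannane, C=C[Sn](CCCC)(CCCC)CCCC
Why: Stille coupling of an enol triflate, run with the CuCl/LiCl acceleration used for congested triflates, attaches C6–C7 to C5 with no base present.

Step 10
Reactants: 15 methyl 4-hydroxybut-2-ynoate
Product: 16 methyl 4-(methoxycarbonyloxy)but-2-ynoate
Conditions: ClCO2Me, pyridine, CH2Cl2, 0 °C
Reagents that add atoms: methyl chloroformate, COC(Cl)=O
Why: O-Acylation of the propargylic alcohol with a chloroformate gives the carbonate that serves as the C17 leaving group in step 13.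

Step 11
Reactants: 14 ring-A diene; 16 methyl 4-(methoxycarbonyloxy)but-2-ynoate
Product: 17 bicyclic 5,8-diene adduct: methyl 3,19-bis(TBS-oxy)-17-(methoxycarbonyloxy)-12,13,14,15,16-pentanorlabda-5,8-dien-11-oate (C20 cis to C19 and to O3)
Conditions: 16 (2 equiv), BHT (cat.), PhMe (2 M), 120 °C, sealed tube
Reagents that add atoms: none
Why: A concerted, asynchronous thermal [4+2] cycloaddition of the s-cis diene C10=C5–C6=C7 with the alkyne forms C7–C8 and C9–C10; the closest known reaction type is the Diels–Alder addition of acetylenic esters to 1-vinyl-2,6,6-trialkylcyclohexenes used to build drimane-type decalins. Ring B is closed by intermolecular [4+2] annulation onto ring A as a 1,4-cyclohexadiene (C5=C6 and C8=C9 remain). The orientation follows from the larger HOMO coefficient at the unsubstituted terminus C7, which bonds to the alkyne carbon β to the ester, so that the ester carbon C11 ends on C9 next to C10 and C17 on C8. The one new stereocentre, the quaternary C10, is set by the C4 centre: in the reactive half-chair the C3 silyloxy group is equatorial, the large C19 CH2OTBS pseudo-axial and the small C18 methyl pseudo-equatorial beside H-6, so the alkyne adds to the diene face opposite C19 and the C10 methyl is turned to the C19 side. The step needs this facial selectivity and enough reactivity from a hindered diene; the bulky silyl groups serve the first, and heat in concentrated solution with a radical inhibitor and no acid (which would isomerise the skipped diene) serves the second.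

Step 12
Reactants: 17 Diels–Alder adduct
Product: 18 trans-fused 8-ene: methyl 3,19-bis(TBS-oxy)-17-(methoxycarbonyloxy)-12,13,14,15,16-pentanorlabd-8-en-11-oate (H-5 trans to C20)
Conditions: Mn(dpm)3 (cat.), PhSiH3, t-BuOOH, i-PrOH, rt
Reagents that add atoms: none
Why: Metal-hydride hydrogen-atom-transfer hydrogenation (Mukaiyama type): H• adds to C6 to give the tertiary C5 radical, which takes its hydrogen on the face opposite the axial C20 and C19 groups and so gives the trans ring fusion, while the tetrasubstituted enoate is too hindered to react and the allylic carbonate is not hydrogenolysed as it could be over Pd/H2.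

Step 13
Reactants: 18 trans-fused enoate carbonate
Product: 19 methyl 3,19-bis(TBS-oxy)-12,13,14,15,16-pentanorlabd-8(17)-en-11-oate (H-9 trans to C20, ester equatorial)
Conditions: SmI2, HMPA, t-BuOH, THF, −78 °C
Reagents that add atoms: none
Why: Samarium diiodide reduction of a γ-acyloxy-α,β-unsaturated ester: two electron transfers expel the carbonate and leave the C17=C8–C9=C11 dienolate, whose kinetic α-protonation at C9 from the face opposite the C10 methyl gives the 8(17)-methylene and the 9-H trans to C20.

Step 14
Reactants: 19 exo-methylene ester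
Product: 20 C11 primary alcohol: 3,19-bis(TBS-oxy)-12,13,14,15,16-pentanorlabd-8(17)-en-11-ol
Conditions: LiAlH4, THF, 0 °C
Reagents that add atoms: none
Why: Hydride reduction of the ester to the primary alcohol; silyl ethers and the isolated alkene are inert to LiAlH4 at 0 °C.

Step 15
Reactants: 20 C11 alcohol
Product: 21 C11 aldehyde: 3,19-bis(TBS-oxy)-12,13,14,15,16-pentanorlabd-8(17)-en-11-al
Conditions: Dess–Martin periodinane, NaHCO3, CH2Cl2, 0 °C → rt
Reagents that add atoms: none
Why: Dess–Martin oxidation under bicarbonate buffer is non-basic enough that the β,γ-unsaturated aldehyde should neither epimerise at C9 nor move its double bond into conjugation.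

Step 16
Reactants: 21 C11 aldehyde
Product: 22 (E)-vinyl iodide: C9–CH=CH–I (C11=C12) on the 3,19-bis(TBS-oxy)-8(17)-ene decalin
Conditions: CrCl2, CHI3, THF/dioxane, 0 °C → rt
Reagents that add atoms: iodoform, IC(I)I
Why: Takai iodo-olefination: the gem-dichromium reagent from iodoform adds to the aldehyde and eliminates to the (E)-vinyl iodide under non-basic conditions that leave C9 untouched.

Step 17
Reactants: 15 methyl 4-hydroxybut-2-ynoate
Product: 24 3-(tributylstannyl)furan-2(5H)-one, via hydroxy stannyl enoate 23 (not isolated)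
Conditions: Bu3SnH, PdCl2(PPh3)2 (cat.), THF, 0 °C → rt; then PPTS (cat.), rt
Reagents that add atoms: tributyltin hydride, CCCC[SnH](CCCC)CCCC
Why: Palladium-catalysed syn-hydrostannation of an ynoate puts tin on the carbon α to the ester and hydrogen on the β-carbon, so the CH2OH and CO2Me groups end cis and close to the butenolide with loss of methanol.

Step 18
Reactants: 22 (E)-vinyl iodide; 24 3-(tributylstannyl)furan-2(5H)-one
Product: 25 3,19-bis-O-TBS-14-deoxy-11,12-didehydroandrographolide
Conditions: Pd2(dba)3 (cat.), AsPh3, CuI, NMP, rt → 40 °C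
Reagents that add atoms: none
Why: Stille coupling with copper(I) co-catalysis joins C12 to C13 with retention of the (E) geometry under neutral conditions that spare the base-sensitive butenolide.

Step 19
Reactants: 25 bis-TBS ether
Product: 26 14-deoxy-11,12-didehydroandrographolide (3,19-diol)
Conditions: HF·pyridine, THF, 0 °C → rt
Reagents that add atoms: none
Why: Fluoride-mediated desilylation with the mildly acidic HF·pyridine removes both TBS groups without the basic conditions that would deprotonate the butenolide at C15.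

Step 20
Reactants: 26 3,19-diol
Product: 27 target, 19-O-acetyl-14-deoxy-11,12-didehydroandrographolide, (3R,4R,5S,9R,10R)
Conditions: Ac2O (1.1 equiv), pyridine, CH2Cl2, −20 → 0 °C
Reagents that add atoms: acetic anhydride, CC(=O)OC(C)=O
Why: Selective acylation: the primary C19 hydroxyl reacts faster than the secondary C3 hydroxyl, which is flanked by the quaternary C4, so one equivalent of anhydride at low temperature should give the 19-monoacetate.

**Compound list**
1 | 2-methylcyclohexane-1,3-dione | CC1C(=O)CCCC1=O | starting material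
2 | allyl acetate | C=CCOC(C)=O | starting material
3 | 2-allyl-2-methylcyclohexane-1,3-dione | C=CCC1(C)C(=O)CCCC1=O | intermediate
4 | (2R,3R)-3-hydroxy-2-methyl-2-(prop-2-en-1-yl)cyclohexan-1-one | O=C1[C@](C)(CC=C)[C@H](O)CCC1 | intermediate
5 | (2R,3R)-2-allyl-3-[(tert-butyldimethylsilyl)oxy]-2-methylcyclohexan-1-one | O=C1[C@](C)(CC=C)[C@H](O[Si](C)(C)C(C)(C)C)CCC1 | intermediate
6 | (2R,3R)-3-[(tert-butyldimethylsilyl)oxy]-2-methyl-2-[(E)-prop-1-en-1-yl]cyclohexan-1-one | O=C1[C@](C)(/C=C/C)[C@H](O[Si](C)(C)C(C)(C)C)CCC1 | intermediate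
7 | lithium enolate of 6 (C5–OLi, C5=C10) | [Li]OC=1[C@](C)(/C=C/C)[C@H](O[Si](C)(C)C(C)(C)C)CCC=1 | intermediate (not isolated)
8 | (2R,3R,6RS)-3-[(tert-butyldimethylsilyl)oxy]-2,6-dimethyl-2-[(E)-prop-1-en-1-yl]cyclohexan-1-one | O=C1[C@](C)(/C=C/C)[C@H](O[Si](C)(C)C(C)(C)C)CCC1C | intermediate
9 | potassium enolate of 8 (tetrasubstituted C5=C10) | [K]OC=1[C@](C)(/C=C/C)[C@H](O[Si](C)(C)C(C)(C)C)CCC=1C | intermediate (not isolated)
10 | (5R,6R)-5-[(tert-butyldimethylsilyl)oxy]-2,6-dimethyl-6-[(E)-prop-1-en-1-yl]cyclohex-1-en-1-yl trifluoromethanesulfonate | FC(F)(F)S(=O)(=O)OC=1[C@](C)(/C=C/C)[C@H](O[Si](C)(C)C(C)(C)C)CCC=1C | intermediate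
11 | C19 aldehyde: 5-TBS-oxy-6-formyl-2,6-dimethylcyclohex-1-en-1-yl triflate, configured as 10 | FC(F)(F)S(=O)(=O)OC=1[C@](C)(C=O)[C@H](O[Si](C)(C)C(C)(C)C)CCC=1C | intermediate (not isolated)
12 | (5R,6R)-5-[(tert-butyldimethylsilyl)oxy]-6-(hydroxymethyl)-2,6-dimethylcyclohex-1-en-1-yl trifluoromethanesulfonate | FC(F)(F)S(=O)(=O)OC=1[C@](C)(CO)[C@H](O[Si](C)(C)C(C)(C)C)CCC=1C | intermediate
13 | (5R,6R)-5-[(tert-butyldimethylsilyl)oxy]-6-{[(tert-butyldimethylsilyl)oxy]methyl}-2,6-dimethylcyclohex-1-en-1-yl trifluoromethanesulfonate | FC(F)(F)S(=O)(=O)OC=1[C@](C)(CO[Si](C)(C)C(C)(C)C)[C@H](O[Si](C)(C)C(C)(C)C)CCC=1C | intermediate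
14 | ring-A diene, tert-butyl{[(1R,6R)-6-[(tert-butyldimethylsilyl)oxy]-2-ethenyl-1,3-dimethylcyclohex-2-en-1-yl]methoxy}dimethylsilane | C=CC=1[C@](C)(CO[Si](C)(C)C(C)(C)C)[C@H](O[Si](C)(C)C(C)(C)C)CCC=1C | intermediate
15 | methyl 4-hydroxybut-2-ynoate | COC(=O)C#CCO | starting material
16 | methyl 4-(methoxycarbonyloxy)but-2-ynoate | COC(=O)OCC#CC(=O)OC | intermediate
17 | Diels–Alder adduct, methyl 3,19-bis(TBS-oxy)-17-(methoxycarbonyloxy)-12,13,14,15,16-pentanorlabda-5,8-dien-11-oate (C20 cis to C19) | COC(=O)OCC=1CC=C2[C@](C)(CO[Si](C)(C)C(C)(C)C)[C@H](O[Si](C)(C)C(C)(C)C)CC[C@@]2(C)C=1C(=O)OC | intermediate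
18 | trans-fused methyl 3,19-bis(TBS-oxy)-17-(methoxycarbonyloxy)-12,13,14,15,16-pentanorlabd-8-en-11-oate | COC(=O)OCC=1CC[C@@H]2[C@](C)(CO[Si](C)(C)C(C)(C)C)[C@H](O[Si](C)(C)C(C)(C)C)CC[C@@]2(C)C=1C(=O)OC | intermediate
19 | methyl 3,19-bis(TBS-oxy)-12,13,14,15,16-pentanorlabd-8(17)-en-11-oate | C=C1CC[C@@H]2[C@](C)(CO[Si](C)(C)C(C)(C)C)[C@H](O[Si](C)(C)C(C)(C)C)CC[C@@]2(C)[C@@H]1C(=O)OC | intermediate
20 | 3,19-bis(TBS-oxy)-12,13,14,15,16-pentanorlabd-8(17)-en-11-ol | C=C1CC[C@@H]2[C@](C)(CO[Si](C)(C)C(C)(C)C)[C@H](O[Si](C)(C)C(C)(C)C)CC[C@@]2(C)[C@@H]1CO | intermediate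
21 | 3,19-bis(TBS-oxy)-12,13,14,15,16-pentanorlabd-8(17)-en-11-al | C=C1CC[C@@H]2[C@](C)(CO[Si](C)(C)C(C)(C)C)[C@H](O[Si](C)(C)C(C)(C)C)CC[C@@]2(C)[C@@H]1C=O | intermediate
22 | (E)-12-iodo-3,19-bis(TBS-oxy)-13,14,15,16-tetranorlabda-8(17),11-diene (vinyl iodide) | C=C1CC[C@@H]2[C@](C)(CO[Si](C)(C)C(C)(C)C)[C@H](O[Si](C)(C)C(C)(C)C)CC[C@@]2(C)[C@@H]1/C=C/I | intermediate
23 | methyl (E)-4-hydroxy-2-(tributylstannyl)but-2-enoate (CH2OH cis to CO2Me) | OC/C=C(\C(=O)OC)[Sn](CCCC)(CCCC)CCCC | intermediate (not isolated)
24 | 3-(tributylstannyl)furan-2(5H)-one | O=C1OCC=C1[Sn](CCCC)(CCCC)CCCC | intermediate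
25 | 3,19-bis-O-TBS-14-deoxy-11,12-didehydroandrographolide | C=C1CC[C@@H]2[C@](C)(CO[Si](C)(C)C(C)(C)C)[C@H](O[Si](C)(C)C(C)(C)C)CC[C@@]2(C)[C@@H]1/C=C/C1=CCOC1=O | intermediate
26 | 14-deoxy-11,12-didehydroandrographolide | C=C1CC[C@@H]2[C@](C)(CO)[C@H](O)CC[C@@]2(C)[C@@H]1/C=C/C1=CCOC1=O | intermediate
27 | 19-O-acetyl-14-deoxy-11,12-didehydroandrographolide (CNP0346413.1) | C=C1CC[C@@H]2[C@](C)(COC(C)=O)[C@H](O)CC[C@@]2(C)[C@@H]1/C=C/C1=CCOC1=O | target

**Step count**
Total: 20 steps. Longest linear sequence: 18 steps (steps 1–9, 11–16, 18–20).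

**Steps most likely to fail**

Step 11. The hindered diene may add the singly activated alkyne too slowly below the temperature at which the C20–C10=C5–C6=C7 unit undergoes a 1,5-hydrogen shift, and part of the alkyne may add in the reverse orientation. The fallback sets out from diene 14 and uses dimethyl acetylenedicarboxylate, which is doubly activated and symmetrical, so that orientation no longer matters. Heating under the conditions of step 11 should give the dimethyl 5,8-diene-11,17-dioate F1. The hydrogenation conditions of step 12 should then give the trans-fused 8-ene diester F2. One equivalent of LiOH in THF/H2O should hydrolyse only the C8 ester, the C9 ester being screened by the quaternary C10, to give the 17-acid 11-methyl ester F3. Reduction of the acid through its mixed anhydride (i-BuOCOCl, N-methylmorpholine; NaBH4) gives the C17 alcohol, which closes onto the neighbouring ester to the 17,11-butenolide F4. SmI2/HMPA/t-BuOH cleaves the allylic C17–O bond, and α-protonation of the dienolate gives the 8(17)-en-11-oic acid F5. Trimethylsilyldiazomethane then returns to the route at ester 19.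

Step 13. Electron transfer to the twisted, tetrasubstituted enoate may be slow, or the dienolate may take its proton at C17 and give the conjugated 8-methyl enoate. The fallback sets out from carbonate 18 and comes back at ester 19 by a palladium-catalysed formate hydrogenolysis of the allylic carbonate (Pd(OAc)2, n-Bu3P, HCO2H/Et3N, THF, 60 °C). Ionisation gives the C17–C8–C9 π-allylpalladium formate, decarboxylation gives a palladium hydride, and the hydride is delivered to the more substituted terminus C9 on the face opposite C20. This replaces electron transfer and protonation by an organometallic hydride transfer and makes no new compound.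

Step 2. The chosen enzyme may deliver hydride to the other enantiotopic carbonyl (trans ketol) or show incomplete enantioface control. The fallback sets out from dione 3 and comes back at ketol 4 by a Corey–Bakshi–Shibata reduction ((S)-2-methyl-CBS-oxazaborolidine (cat.), catecholborane, PhMe, −60 °C). With the quaternary carbon as the large group the usual model predicts the (3R) carbinol, and attack anti to the larger allyl group selects the carbonyl that gives the cis ketol. Any trans ketol would be removed by chromatography.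

Further compounds
F1 | step 11 | dimethyl 3,19-bis(TBS-oxy)-12,13,14,15,16-pentanorlabda-5,8-diene-11,17-dioate | COC(=O)C=1CC=C2[C@](C)(CO[Si](C)(C)C(C)(C)C)[C@H](O[Si](C)(C)C(C)(C)C)CC[C@@]2(C)C=1C(=O)OC
F2 | step 11 | trans-fused dimethyl 3,19-bis(TBS-oxy)-12,13,14,15,16-pentanorlabd-8-ene-11,17-dioate | COC(=O)C=1CC[C@@H]2[C@](C)(CO[Si](C)(C)C(C)(C)C)[C@H](O[Si](C)(C)C(C)(C)C)CC[C@@]2(C)C=1C(=O)OC
F3 | step 11 | 17-carboxylic acid 11-methyl ester of F2 | OC(=O)C=1CC[C@@H]2[C@](C)(CO[Si](C)(C)C(C)(C)C)[C@H](O[Si](C)(C)C(C)(C)C)CC[C@@]2(C)C=1C(=O)OC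
F4 | step 11 | 17,11-butenolide (C17H2–O–C11=O fused at C8=C9) | O=C1OCC=2CC[C@@H]3[C@](C)(CO[Si](C)(C)C(C)(C)C)[C@H](O[Si](C)(C)C(C)(C)C)CC[C@@]3(C)C1=2
F5 | step 11 | 3,19-bis(TBS-oxy)-12,13,14,15,16-pentanorlabd-8(17)-en-11-oic acid | C=C1CC[C@@H]2[C@](C)(CO[Si](C)(C)C(C)(C)C)[C@H](O[Si](C)(C)C(C)(C)C)CC[C@@]2(C)[C@@H]1C(=O)O
F0 | step 13 | none | none
F0 | step 2 | none | none
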